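**Strategy.** The route rests on disconnecting ring B of the drimane bicycle at its tetrasubstituted C8=C9 alkene (drimane numbering). An intramolecular Horner–Wadsworth–Emmons reaction of keto phosphonoacetate 15 makes this double bond, closes ring B and leaves an ester as chain carbon C11 in one operation. It exploits two features. C8=C9 bears no stereocentre. Ring A with its three methyl groups, C5–H and C6–C7–C8(CH3) map onto the C13 skeleton of α-ionone. Precursor 15 is a trans-1,2-disubstituted cyclohexane: quaternary C10 carries CH(PO3Et2)CO2Et, C5 a 3-oxobutyl arm. C10 is set by a suprafacial Claisen rearrangement. The chain is attached by B-alkyl Suzuki coupling to an (R)-butenolide vinyl iodide.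

Key step: step 11

Remark on the target: it is read as a (5S,10S)-drim-8-ene (10-CH3 and 5-H trans) with an (E)-enal and an (R)-configured butenolide C5. The CH2OH sits on butenolide carbon C4 and the chain on C5, so the lactone is built from methyl (R)-glycidate. The decalin requires the (S)-configured ionone ring carbon.

Assumption (step 5): the lipase is taken to acylate the (1S,4S)-enantiomer of 6; should it prefer the antipode, the recovered alcohol is 8 itself and step 6 falls away.

**Step 1**
Reactants: 1 (±)-α-ionone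
Product: 3 (±)-dihydro-α-ionone [4-(2,6,6-trimethylcyclohex-2-en-1-yl)butan-2-one], via triethylsilyl enol ether 2 (not isolated)
Conditions: Et3SiH, RhCl(PPh3)3 (cat.), toluene, 50 °C; then K2CO3 (cat.), MeOH, rt
Reagents that add atoms: none
Why: Rh-catalysed 1,4-hydrosilylation with a monohydrosilane adds only across the conjugated enone, leaves the hindered trisubstituted ring alkene alone, and methanolysis of the silyl enol ether releases the saturated methyl ketone.

**Step 2**
Reactants: 3 (±)-dihydro-α-ionone
Product: 4 (±)-2-methyl-2-[2-(2,6,6-trimethylcyclohex-2-en-1-yl)ethyl]-1,3-dioxolane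
Conditions: HOCH2CH2OH, PPTS (cat.), benzene, reflux, Dean–Stark
Reagents that add atoms: ethylene glycol, OCCO
Why: Acid-catalysed ketalisation with azeotropic removal of water masks the only carbonyl group for the later hydride and enolate steps, and the weak acid should not move the ring alkene.

**Step 3**
Reactants: 4 (±)-dioxolane of dihydro-α-ionone
Product: 5 (±)-3,5,5-trimethyl-4-[2-(2-methyl-1,3-dioxolan-2-yl)ethyl]cyclohex-2-en-1-one
Conditions: t-BuOOH, Rh2(cap)4 (cat.), K2CO3, CH2Cl2, rt
Reagents that add atoms: tert-butyl hydroperoxide, CC(C)(C)OO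
Why: Radical allylic C–H oxidation (dirhodium caprolactamate/TBHP) attacks the only unhindered secondary allylic CH2 of the ring, because the tertiary allylic C–H beside CMe2 and the vinylic methyl react more slowly, and gives the enone.

**Step 4**
Reactants: 5 (±)-enone
Product: 6 (±)-trans-3,5,5-trimethyl-4-[2-(2-methyl-1,3-dioxolan-2-yl)ethyl]cyclohex-2-en-1-ol, (1S*,4S*)
Conditions: L-Selectride, THF, −78 °C; then NaOH, H2O2, 0 °C
Reagents that add atoms: none
Why: A β,β-disubstituted cyclohexenone undergoes 1,2-reduction with this bulky borohydride, which should approach anti to the axial methyl of CMe2, i.e. on the face of the pseudoaxial side chain, so the new carbinol carries OH trans to the chain (any cis isomer is removed by chromatography).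

**Step 5**
Reactants: 6 (±)-trans-allylic alcohol
Product: 7 (1S,4S)-3,5,5-trimethyl-4-[2-(2-methyl-1,3-dioxolan-2-yl)ethyl]cyclohex-2-en-1-yl acetate
Conditions: lipase AK (Pseudomonas fluorescens), vinyl acetate, MTBE, 30 °C, stopped below half conversion
Reagents that add atoms: vinyl acetate, C=COC(C)=O
Why: Lipase-catalysed kinetic resolution by irreversible transesterification; with the CH2–CMe2 flank as large and the flat vinylic CH as medium group, the Kazlauskas rule predicts faster acylation of the (1S)-carbinol, and since the relative configuration is fixed this also secures the ring CH (future C5).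

**Step 6**
Reactants: 7 (1S,4S)-acetate
Product: 8 (1S,4S)-3,5,5-trimethyl-4-[2-(2-methyl-1,3-dioxolan-2-yl)ethyl]cyclohex-2-en-1-ol
Conditions: K2CO3 (cat.), MeOH, rt
Reagents that add atoms: none
Why: Base-catalysed transesterification (methanolysis) cleaves the acetate at the acyl carbon, so the carbinol configuration and the ketal are untouched.

**Step 7**
Reactants: 8 (1S,4S)-allylic alcohol; 9 triethyl orthoacetate
Product: 11 ethyl 2-{(1S,6S)-1,5,5-trimethyl-6-[2-(2-methyl-1,3-dioxolan-2-yl)ethyl]cyclohex-2-en-1-yl}acetate, via mixed ketene acetal 10 (not isolated)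
Conditions: 9 (excess), EtCO2H (cat.), 140 °C, EtOH distilled off
Reagents that add atoms: none
Why: Johnson–Claisen rearrangement; orthoester exchange and loss of ethanol give 10, whose suprafacial [3,3] shift delivers CH2CO2Et to the methyl-bearing alkene carbon on the face that carried oxygen, anti to the neighbouring side chain, which sets quaternary C10.

**Step 8**
Reactants: 11 cyclohexenyl acetate ester
Product: 12 ethyl 2-{(1R,2S)-1,3,3-trimethyl-2-[2-(2-methyl-1,3-dioxolan-2-yl)ethyl]cyclohexyl}acetate
Conditions: H2 (1 atm), Pd/C, EtOAc, rt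
Reagents that add atoms: none
Why: Heterogeneous catalytic hydrogenation saturates the only C=C bond, a cis-disubstituted ring alkene, creates no stereocentre and leaves ester and ketal alone (the descriptor at C1 changes only through CIP ranking).

**Step 9**
Reactants: 12 saturated ester ketal
Product: 14 ethyl 2-(diethoxyphosphoryl)-2-{(1S,2S)-1,3,3-trimethyl-2-[2-(2-methyl-1,3-dioxolan-2-yl)ethyl]cyclohexyl}acetate (both epimers at the P-bearing carbon), via phosphonite 13 (not isolated)
Conditions: LDA (2.2 equiv), THF, −78 °C; ClP(OEt)2, −78 °C to rt; then 30 % H2O2, 0 °C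
Reagents that add atoms: diethyl chlorophosphite, CCOP(Cl)OCC; hydrogen peroxide, OO
Why: Enolate C-phosphinylation followed by P(III) to P(V) oxidation; the soft chlorophosphite reacts at carbon of the lithium ester enolate, the second equivalent of base keeps the more acidic product deprotonated, and the new CH centre is an inconsequential epimer mixture.

**Step 10**
Reactants: 14 phosphonoacetate ketal
Product: 15 ethyl 2-(diethoxyphosphoryl)-2-[(1S,2S)-1,3,3-trimethyl-2-(3-oxobutyl)cyclohexyl]acetate (both epimers at the P-bearing carbon)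
Conditions: 1 M HCl, THF, rt
Reagents that add atoms: water, O
Why: Acid-catalysed ketal hydrolysis frees the methyl ketone, while the carboxylic and phosphonic esters are stable to dilute acid at room temperature.

**Step 11**
Reactants: 15 keto phosphonoacetate
Product: 16 ethyl (4aS,8aS)-2,5,5,8a-tetramethyl-3,4,4a,5,6,7,8,8a-octahydronaphthalene-1-carboxylate (ethyl drim-8-en-11-oate)
Conditions: NaH (1.0 equiv), THF (high dilution), 0 °C to reflux
Reagents that add atoms: none
Why: NaH removes the phosphonoacetate C–H, by far the most acidic proton of 15, so both C9 epimers merge into one planar stabilised carbanion while the methyl ketone stays un-enolised and the ester, now part of the anion, is shielded from Claisen-type attack. The carbanion adds to ketone carbon C8 and the β-oxido phosphonate closes to an oxaphosphetane that collapses by syn-elimination of sodium diethyl phosphate, which puts the double bond between C8 and C9 and nowhere else. The closest known reaction type is the intramolecular Horner–Wadsworth–Emmons cyclisation of ω-keto phosphonoacetates to cyclohexene carboxylates, and quaternary C10 beside the nucleophilic carbon makes this a hindered member of that class, hence the heating. Ring B closes in the 6-(enolexo)-exo-trig mode. No stereocentre is created, and C5 and C10 are not touched. The step needs chemoselective carbanion formation, secured by the pKa gap, and intramolecular rather than intermolecular attack, secured by the trans-diequatorial placing of both arms on the ring A chair, by dilution and by one equivalent of an irreversible base, which also leaves nothing to deconjugate 16.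

**Step 12**
Reactants: 16 decalin ester
Product: 17 [(4aS,8aS)-2,5,5,8a-tetramethyl-3,4,4a,5,6,7,8,8a-octahydronaphthalen-1-yl]methanol (drim-8-en-11-ol)
Conditions: LiAlH4, Et2O, 0 °C to rt
Reagents that add atoms: none
Why: Hydride reduction of the hindered conjugated ester gives the primary allylic alcohol, conjugate reduction being blocked at the tetrasubstituted alkene.

**Step 13**
Reactants: 17 allylic alcohol
Product: 18 (4aS,8aS)-2,5,5,8a-tetramethyl-3,4,4a,5,6,7,8,8a-octahydronaphthalene-1-carbaldehyde
Conditions: TPAP (cat.), NMO, 4 Å MS, CH2Cl2, rt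
Reagents that add atoms: none
Why: Ley–Griffith oxidation converts the primary allylic alcohol into the enal under neutral conditions without touching the tetrasubstituted alkene, and the aldehyde has no α-hydrogen to epimerise.

**Step 14**
Reactants: 18 enal
Product: 19 (4aS,8aS)-1-ethenyl-2,5,5,8a-tetramethyl-3,4,4a,5,6,7,8,8a-octahydronaphthalene
Conditions: Ph3PCH3Br, KOt-Bu, THF, 0 °C to rt
Reagents that add atoms: methyltriphenylphosphonium bromide, C[P+](c1ccccc1)(c1ccccc1)c1ccccc1.[Br-]
Why: Wittig methylenation with the small non-stabilised ylide works on aldehydes of the β-cyclocitral type that are flanked by a quaternary carbon, and adds chain carbon C12.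

**Step 15**
Reactants: 20 4-methoxybenzyl alcohol; 21 tributyl(iodomethyl)stannane
Product: 22 tributyl{[(4-methoxybenzyl)oxy]methyl}stannane
Conditions: NaH, THF–DMF, 0 °C to rt
Reagents that add atoms: none
Why: Williamson ether synthesis; the alkoxide displaces the primary iodide of 21 by SN2 and gives the precursor of a protected hydroxymethyl anion.

**Step 16**
Reactants: 23 tert-butyldimethyl(prop-2-yn-1-yloxy)silane; 24 methyl (R)-glycidate
Product: 25 methyl (2R)-6-[(tert-butyldimethylsilyl)oxy]-2-hydroxyhex-4-ynoate
Conditions: 23, n-BuLi, THF, −78 °C; BF3·OEt2; then 24, −78 °C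
Reagents that add atoms: none
Why: BF3-promoted epoxide opening by a lithium acetylide occurs by SN2 at the unsubstituted epoxide carbon and spares the ester at −78 °C, so the stereocentre of 24 (future butenolide C5) is carried over unchanged.

**Step 17**
Reactants: 25 α-hydroxy ester
Product: 26 (2R)-6-[(tert-butyldimethylsilyl)oxy]-2-hydroxy-N-methoxy-N-methylhex-4-ynamide
Conditions: MeNH(OMe)·HCl, i-PrMgCl, THF, −20 to 0 °C
Reagents that add atoms: N,O-dimethylhydroxylamine hydrochloride, CNOC.Cl
Why: Weinreb amide formation by aminolysis of the ester with the magnesium amide tolerates the free (deprotonated) hydroxyl group and is not expected to epimerise the α-carbon.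

**Step 18**
Reactants: 26 Weinreb amide; 22 alkoxymethylstannane
Product: 28 (3R)-7-[(tert-butyldimethylsilyl)oxy]-3-hydroxy-1-[(4-methoxybenzyl)oxy]hept-5-yn-2-one, via lithiomethyl PMB ether 27 (not isolated)
Conditions: 22 (2.2 equiv), n-BuLi, THF, −78 °C; then 26, −78 °C
Reagents that add atoms: none
Why: Tin–lithium exchange gives the α-alkoxy organolithium, of which one equivalent deprotonates the OH and the second adds to the Weinreb amide (Weinreb ketone synthesis), the stable chelate preventing over-addition until the cold quench.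

**Step 19**
Reactants: 28 α-hydroxy ketone
Product: 30 (5R)-5-{4-[(tert-butyldimethylsilyl)oxy]but-2-yn-1-yl}-4-{[(4-methoxybenzyl)oxy]methyl}furan-2(5H)-one, via acyl ylide 29 (not isolated)
Conditions: Ph3P=C=C=O, toluene, 80 °C
Reagents that add atoms: (triphenylphosphoranylidene)ketene, O=C=C=P(c1ccccc1)(c1ccccc1)c1ccccc1
Why: The Bestmann ylide adds the secondary OH across its ketene and the resulting stabilised ylide undergoes an intramolecular Wittig olefination with the neighbouring ketone, which closes the butenolide regiospecifically under neutral conditions without involving C5.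

**Step 20**
Reactants: 30 silyl-protected butenolide
Product: 31 (5R)-5-(4-hydroxybut-2-yn-1-yl)-4-{[(4-methoxybenzyl)oxy]methyl}furan-2(5H)-one
Conditions: HF·pyridine, THF, 0 °C
Reagents that add atoms: none
Why: Fluoride-mediated desilylation in a weakly acidic medium frees the propargylic alcohol and avoids any base that could deprotonate butenolide C5; the PMB ether is inert.

**Step 21**
Reactants: 31 propargylic alcohol
Product: 33 (5R)-5-[(2Z)-4-hydroxy-3-iodobut-2-en-1-yl]-4-{[(4-methoxybenzyl)oxy]methyl}furan-2(5H)-one, via alkenylstannane 32 (not isolated)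
Conditions: Bu3SnH, [Cp*RuCl]4 (cat.), CH2Cl2, rt; then I2, 0 °C
Reagents that add atoms: iodine, II
Why: Hydroxyl-directed ruthenium-catalysed trans-hydrostannation places tin on the alkyne carbon next to CH2OH and hydrogen anti to it, and iododestannylation with retention gives the (Z)-iodide in which iodine is cis to the CH2 leading to the lactone.

**Step 22**
Reactants: 19 vinyl decalin; 33 (Z)-iodoalkenol
Product: 35 (5R)-5-[(2E)-3-(hydroxymethyl)-5-{(4aS,8aS)-2,5,5,8a-tetramethyl-3,4,4a,5,6,7,8,8a-octahydronaphthalen-1-yl}pent-2-en-1-yl]-4-{[(4-methoxybenzyl)oxy]methyl}furan-2(5H)-one, via B-alkyl-9-BBN borane 34 (not isolated)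
Conditions: 19, 9-BBN, THF, rt; then 33, PdCl2(dppf), AsPh3, Cs2CO3, DMF–H2O, rt
Reagents that add atoms: none
Why: 9-BBN hydroborates only the terminal CH2 of the vinyl group (anti-Markovnikov, the tetrasubstituted alkene is inert), and the B-alkyl Suzuki–Miyaura coupling replaces iodine with retention, which fixes the trisubstituted alkene geometry.

**Step 23**
Reactants: 35 allylic alcohol
Product: 36 (2E)-4-[(2R)-3-{[(4-methoxybenzyl)oxy]methyl}-5-oxo-2,5-dihydrofuran-2-yl]-2-{2-[(4aS,8aS)-2,5,5,8a-tetramethyl-3,4,4a,5,6,7,8,8a-octahydronaphthalen-1-yl]ethyl}but-2-enal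
Conditions: MnO2, CH2Cl2, rt
Reagents that add atoms: none
Why: Manganese dioxide allylic oxidation acts on the only free hydroxyl group under neutral conditions and gives the enal in its thermodynamically preferred E geometry.

**Step 24**
Reactants: 36 PMB-protected enal
Product: 37 target CNP0197865.2
Conditions: DDQ, CH2Cl2–pH 7 buffer, 0 °C
Reagents that add atoms: none
Why: Oxidative PMB ether cleavage with DDQ runs by hydride abstraction at the electron-rich benzylic CH2 in buffered neutral medium, which spares the base-sensitive enal and butenolide units and the alkenes.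

**Compound list**

| No. | Name | SMILES | Role |
|---|---|---|---|
| 1 | (±)-α-ionone | CC1=CCCC(C)(C)C1/C=C/C(C)=O | starting material |
| 2 | triethylsilyl enol ether of dihydro-α-ionone (racemic) | CC1=CCCC(C)(C)C1CC=C(C)O[Si](CC)(CC)CC | intermediate |
| 3 | (±)-dihydro-α-ionone | CC1=CCCC(C)(C)C1CCC(C)=O | intermediate |
| 4 | (±)-2-methyl-2-[2-(2,6,6-trimethylcyclohex-2-en-1-yl)ethyl]-1,3-dioxolane | CC1=CCCC(C)(C)C1CCC2(C)OCCO2 | intermediate |
| 5 | (±)-3,5,5-trimethyl-4-[2-(2-methyl-1,3-dioxolan-2-yl)ethyl]cyclohex-2-en-1-one | CC1=CC(=O)CC(C)(C)C1CCC2(C)OCCO2 | intermediate |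
| 6 | (±)-trans-allylic alcohol (racemate, both enantiomers written) | O[C@@H]1C=C(C)[C@@H](CCC2(C)OCCO2)C(C)(C)C1.O[C@H]1C=C(C)[C@H](CCC2(C)OCCO2)C(C)(C)C1 | intermediate |
| 7 | (1S,4S)-allylic acetate | CC(=O)O[C@@H]1C=C(C)[C@@H](CCC2(C)OCCO2)C(C)(C)C1 | intermediate |
| 8 | (1S,4S)-allylic alcohol | O[C@@H]1C=C(C)[C@@H](CCC2(C)OCCO2)C(C)(C)C1 | intermediate |
| 9 | triethyl orthoacetate | CCOC(C)(OCC)OCC | starting material |
| 10 | 1-ethoxyvinyl ether of 8 (mixed ketene acetal) | C=C(OCC)O[C@@H]1C=C(C)[C@@H](CCC2(C)OCCO2)C(C)(C)C1 | intermediate |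
| 11 | ethyl 2-{(1S,6S)-1,5,5-trimethyl-6-[2-(2-methyl-1,3-dioxolan-2-yl)ethyl]cyclohex-2-en-1-yl}acetate | CCOC(=O)C[C@@]1(C)C=CCC(C)(C)[C@@H]1CCC2(C)OCCO2 | intermediate |
| 12 | ethyl 2-{(1R,2S)-1,3,3-trimethyl-2-[2-(2-methyl-1,3-dioxolan-2-yl)ethyl]cyclohexyl}acetate | CCOC(=O)C[C@@]1(C)CCCC(C)(C)[C@@H]1CCC2(C)OCCO2 | intermediate |
| 13 | α-(diethoxyphosphanyl) ester (phosphonite, epimers) | CCOC(=O)C(P(OCC)OCC)[C@@]1(C)CCCC(C)(C)[C@@H]1CCC2(C)OCCO2 | intermediate |
| 14 | phosphonoacetate ketal (epimers at the P-bearing carbon) | CCOC(=O)C(P(=O)(OCC)OCC)[C@@]1(C)CCCC(C)(C)[C@@H]1CCC2(C)OCCO2 | intermediate |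
| 15 | keto phosphonoacetate, key-step precursor (epimers at the P-bearing carbon) | CCOC(=O)C(P(=O)(OCC)OCC)[C@@]1(C)CCCC(C)(C)[C@@H]1CCC(C)=O | intermediate |
| 16 | ethyl drim-8-en-11-oate, key-step product | CC1=C(C(=O)OCC)[C@@]2(C)CCCC(C)(C)[C@@H]2CC1 | intermediate |
| 17 | drim-8-en-11-ol | CC1=C(CO)[C@@]2(C)CCCC(C)(C)[C@@H]2CC1 | intermediate |
| 18 | drim-8-en-11-al | CC1=C(C=O)[C@@]2(C)CCCC(C)(C)[C@@H]2CC1 | intermediate |
| 19 | 9-vinyl drim-8-ene diene | CC1=C(C=C)[C@@]2(C)CCCC(C)(C)[C@@H]2CC1 | intermediate |
| 20 | 4-methoxybenzyl alcohol | COc1ccc(CO)cc1 | starting material |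
| 21 | tributyl(iodomethyl)stannane | CCCC[Sn](CI)(CCCC)CCCC | starting material |
| 22 | tributyl{[(4-methoxybenzyl)oxy]methyl}stannane | COc1ccc(COC[Sn](CCCC)(CCCC)CCCC)cc1 | intermediate |
| 23 | tert-butyldimethyl(prop-2-yn-1-yloxy)silane | C#CCO[Si](C)(C)C(C)(C)C | starting material |
| 24 | methyl (R)-glycidate | COC(=O)[C@H]1CO1 | starting material |
| 25 | methyl (2R)-6-(TBS-oxy)-2-hydroxyhex-4-ynoate | COC(=O)[C@H](O)CC#CCO[Si](C)(C)C(C)(C)C | intermediate |
| 26 | (2R)-Weinreb amide | CON(C)C(=O)[C@H](O)CC#CCO[Si](C)(C)C(C)(C)C | intermediate |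
| 27 | [(4-methoxybenzyl)oxy]methyllithium | [Li]COCc1ccc(OC)cc1 | intermediate |
| 28 | (3R)-α-hydroxy ketone | COc1ccc(COCC(=O)[C@H](O)CC#CCO[Si](C)(C)C(C)(C)C)cc1 | intermediate |
| 29 | (triphenylphosphoranylidene)acetate ester of 28 | COc1ccc(COCC(=O)[C@@H](CC#CCO[Si](C)(C)C(C)(C)C)OC(=O)C=P(c2ccccc2)(c2ccccc2)c2ccccc2)cc1 | intermediate |
| 30 | (5R)-butenolide, TBS and PMB protected | CC(C)(C)[Si](C)(C)OCC#CC[C@H]1OC(=O)C=C1COCc2ccc(OC)cc2 | intermediate |
| 31 | (5R)-butenolide propargylic alcohol | OCC#CC[C@H]1OC(=O)C=C1COCc2ccc(OC)cc2 | intermediate |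
| 32 | (Z)-alkenylstannane | OC/C([Sn](CCCC)(CCCC)CCCC)=C/C[C@H]1OC(=O)C=C1COCc2ccc(OC)cc2 | intermediate |
| 33 | (Z)-iodoalkenol butenolide | OC/C(I)=C/C[C@H]1OC(=O)C=C1COCc2ccc(OC)cc2 | intermediate |
| 34 | B-[2-(drim-8-en-9-yl)ethyl]-9-BBN | CC1=C(CCB3C4CCCC3CCC4)[C@@]2(C)CCCC(C)(C)[C@@H]2CC1 | intermediate |
| 35 | coupled (E)-allylic alcohol, PMB ether | CC1=C(CC/C(CO)=C\C[C@H]3OC(=O)C=C3COCc4ccc(OC)cc4)[C@@]2(C)CCCC(C)(C)[C@@H]2CC1 | intermediate |
| 36 | (E)-enal, PMB ether | CC1=C(CC/C(C=O)=C\C[C@H]3OC(=O)C=C3COCc4ccc(OC)cc4)[C@@]2(C)CCCC(C)(C)[C@@H]2CC1 | intermediate |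
| 37 | CNP0197865.2 | CC1=C(CC/C(C=O)=C\C[C@H]2OC(=O)C=C2CO)[C@@]2(C)CCCC(C)(C)[C@@H]2CC1 | target |

**Step count.** Total: 24 steps. Longest linear sequence: 17 steps (steps 1–14 and 22–24, from α-ionone). The butenolide branch takes steps 15–21.

**The three steps most likely to fail**

1. **Step 11.** The carbanion beside quaternary C10 may add to the ketone too slowly or reversibly, so that proton shuttling to the ketone and intermolecular condensation take over.
 - The fallback forms the same C8–C9 bond by Lewis-acid chemistry. It sets out from ester ketal 12 and comes back at 16.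
 - LDA/TMSCl should convert 12 into the ketene silyl acetal F1.
 - TiCl4 in CH2Cl2 at −78 °C ionises the dioxolane to an oxocarbenium ion. The ketene acetal traps it in an intramolecular Mukaiyama aldol-type cyclisation to the β-(2-hydroxyethoxy) decalin ester F2.
 - NaOEt in EtOH then expels ethylene glycol by E1cB elimination, which can only lead to the conjugated ester 16.

2. **Step 7.** Acid and heat may ionise and dehydrate the allylic alcohol or exchange the ketal faster than the congested sigmatropic shift, which runs syn to the axial ring methyl, can proceed.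
 - The fallback is an Ireland–Claisen rearrangement under basic, lower-temperature conditions. It sets out from acetate 7 (so step 6 is skipped) and comes back at 11.
 - LDA and TBSCl in THF–DMPU at −78 °C should give the silyl ketene acetal F3.
 - Warming in toluene effects the same suprafacial [3,3] shift to the silyl ester F4.
 - Mild aqueous K2CO3/MeOH followed by buffered acidification gives the carboxylic acid F5.
 - EtI/K2CO3 in DMF gives 11.

3. **Step 22.** The aqueous base of the coupling may deprotonate butenolide C5 and erode its configuration, or protodeboronation may outrun a slow transmetalation.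
 - The fallback is a base-free Negishi coupling. It sets out from borane 34 and iodide 33 and comes back at 35.
 - Oxidation of 34 (NaBO3) should give the homoallylic alcohol F6.
 - Appel-type iodination (I2, PPh3, imidazole) gives the primary iodide F7.
 - Zinc insertion (Zn, LiCl, THF) gives the alkylzinc iodide F8.
 - In parallel, 33 is silylated (TESCl, imidazole) to the triethylsilyl ether F9.
 - Pd-catalysed coupling of F8 with F9 in THF at rt gives the silyl ether F10, and PPTS in MeOH releases 35.

**Further compounds**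
F1 | step 11 | ketene ethyl trimethylsilyl acetal of 12 | CCOC(O[Si](C)(C)C)=C[C@@]1(C)CCCC(C)(C)[C@@H]1CCC2(C)OCCO2
F2 | step 11 | ethyl 8-(2-hydroxyethoxy)driman-11-oate (mixture at C8 and C9) | CC1(OCCO)C(C(=O)OCC)[C@@]2(C)CCCC(C)(C)[C@@H]2CC1
F3 | step 7 | tert-butyldimethylsilyl ketene acetal of 7 | C=C(O[Si](C)(C)C(C)(C)C)O[C@@H]1C=C(C)[C@@H](CCC2(C)OCCO2)C(C)(C)C1
F4 | step 7 | tert-butyldimethylsilyl ester of the rearranged acid | CC(C)(C)[Si](C)(C)OC(=O)C[C@@]1(C)C=CCC(C)(C)[C@@H]1CCC2(C)OCCO2
F5 | step 7 | 2-{(1S,6S)-1,5,5-trimethyl-6-[2-(2-methyl-1,3-dioxolan-2-yl)ethyl]cyclohex-2-en-1-yl}acetic acid | OC(=O)C[C@@]1(C)C=CCC(C)(C)[C@@H]1CCC2(C)OCCO2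
F6 | step 22 | 2-(drim-8-en-9-yl)ethanol | CC1=C(CCO)[C@@]2(C)CCCC(C)(C)[C@@H]2CC1
F7 | step 22 | 2-(drim-8-en-9-yl)ethyl iodide | CC1=C(CCI)[C@@]2(C)CCCC(C)(C)[C@@H]2CC1
F8 | step 22 | 2-(drim-8-en-9-yl)ethylzinc iodide | CC1=C(CC[Zn]I)[C@@]2(C)CCCC(C)(C)[C@@H]2CC1
F9 | step 22 | triethylsilyl ether of 33 | CC[Si](CC)(CC)OC/C(I)=C/C[C@H]1OC(=O)C=C1COCc2ccc(OC)cc2
F10 | step 22 | triethylsilyl ether of 35 | CC1=C(CC/C(CO[Si](CC)(CC)CC)=C\C[C@H]3OC(=O)C=C3COCc4ccc(OC)cc4)[C@@]2(C)CCCC(C)(C)[C@@H]2CC1
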